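Everything rests on cutting ring C of the lower (catechin) unit across its two opposite bonds, the aryl ether bond O1–C8a and C2–C3: a formal hetero-Diels–Alder retron once C4 carries a temporary ketone, which makes C3 nucleophilic (silyl enol ether) and the ortho carbon C8a of ring A electrophilic (C–F). In one flask a catalytic asymmetric Mukaiyama aldol joins C3 to 3,4-bis(benzyloxy)benzaldehyde, and fluoride then closes the alkoxide O1 onto C8a by SNAr, releasing only Me3SiF. The precursor is the TMS enol ether of an α-benzyloxy 2-fluoroaryl ketone. The same annulation builds the upper unit; C4(upper)–C8(lower) coupling and one hydrogenolysis finish.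

Key step: step 4

Remark on the chemistry (assumption): flavan numbering (O1, C2, C3, C4, C4a, C5–C8, C8a) is used for both units. The target is read as the all-trans dimer, upper unit (2R,3S,4S) linked from C4 to C8 of a (2R,3S) catechin unit. The antipode of the aldol catalyst is the one that directs the enol silane onto the Si face of aldehyde 6; it is to be assigned on the first run.

Step 1
Reactants: 1 1,3,5-trifluorobenzene
Product: 2 1,3-bis(benzyloxy)-5-fluorobenzene
Conditions: BnOH (2.05 equiv), NaH (2.1 equiv), NMP, 0 °C → 80 °C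
Reagents that add atoms: benzyl alcohol, OCc1ccccc1
Why: Twofold SNAr by sodium benzyl oxide; each alkoxy group introduced makes the ring less electrophilic, so the third fluorine should survive under stoichiometric control.

Step 2
Reactants: 2 1,3-bis(benzyloxy)-5-fluorobenzene; 3 2-(benzyloxy)acetic acid
Product: 4 2-(benzyloxy)-1-[2,4-bis(benzyloxy)-6-fluorophenyl]ethan-1-one
Conditions: (CF3CO)2O, cat. H3PO4, CH2Cl2, 0 °C → rt
Reagents that add atoms: none
Why: Friedel–Crafts acylation through the mixed trifluoroacetic anhydride (no metal Lewis acid, so the benzyl ethers should survive), expected at the position ortho to fluorine and para to a benzyloxy group, which is less hindered than the site between the two benzyloxy groups.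

Step 3
Reactants: 4 2-(benzyloxy)-1-[2,4-bis(benzyloxy)-6-fluorophenyl]ethan-1-one
Product: 5 (Z)-{[2-(benzyloxy)-1-(2,4-bis(benzyloxy)-6-fluorophenyl)ethenyl]oxy}trimethylsilane
Conditions: TMSOTf, Et3N, CH2Cl2, 0 °C
Reagents that add atoms: trimethylsilyl trifluoromethanesulfonate, C[Si](C)(C)OS(=O)(=O)C(F)(F)F
Why: Soft enolisation and O-silylation on the only enolisable side (the CH2OBn carbon, the future C3); the Z isomer is expected but the geometry is not decisive for the open-transition-state aldol that follows.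

Step 4
Reactants: 5 (Z)-{[2-(benzyloxy)-1-(2,4-bis(benzyloxy)-6-fluorophenyl)ethenyl]oxy}trimethylsilane; 6 3,4-bis(benzyloxy)benzaldehyde
Product: 8 (2R,3R)-3,5,7-tris(benzyloxy)-2-[3,4-bis(benzyloxy)phenyl]chroman-4-one, via silyl aldolate 7 (not isolated)
Conditions: N-tosyltryptophan-derived B-butyl-1,3,2-oxazaborolidin-5-one (20 mol %), EtCN, −78 °C; then CsF (0.3 equiv), DMF, −78 °C → rt
Reagents that add atoms: none
Why: The boron Lewis acid activates aldehyde 6 and the enol silane 5 adds through an open transition state (catalytic asymmetric Mukaiyama aldol, C2–C3 bond), the silyl group passing to the aldolate oxygen to give 7; fluoride then cleaves O–Si, and the alkoxide O1 adds to the fluorine-bearing carbon C8a ortho to the ketone and expels fluoride, which carries the chain as Me3SiF forms (SNAr, O1–C8a bond). The closest known reaction types are the Lewis-acid-catalysed aldol–dihydropyranone annulation of 1-methoxy-3-silyloxybutadienes with aldehydes (the stepwise hetero-Diels–Alder) and the closure of 2-fluoroaryl β-hydroxy ketones to chroman-4-ones; the aryl fluoride here takes the part of the methoxy leaving group of such a diene. Ring C closes by intramolecular addition–elimination at the aromatic carbon C8a through a Meisenheimer adduct whose charge rests on the ortho carbonyl, formally 6-endo-trig with respect to the C8a=C4a–C4=O vinylogous acyl fluoride, the same mode as a chalcone-to-flavanone oxa-Michael closure. C2 (R) is set by the catalyst, which shields one face of the bound aldehyde so that attack occurs on the Si face; C3 (R) is set by thermodynamics, because it is α to the ketone and equilibrates under fluoride to the trans-diequatorial arrangement, so both aldol diastereomers converge (the anti adduct is shown as 7). The step needs enantiofacial selectivity, supplied by the catalyst, and closure through O1 alone, secured by the benzyl group on O3 (no five-membered closure) and by the single fluorine on ring A.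

Step 5
Reactants: 8 (2R,3R)-3,5,7-tris(benzyloxy)-2-[3,4-bis(benzyloxy)phenyl]chroman-4-one
Product: 10 (2R,3S)-3,5,7-tris(benzyloxy)-2-[3,4-bis(benzyloxy)phenyl]chromane (penta-O-benzyl-(+)-catechin), via 4-carbinol 9 (not isolated)
Conditions: NaBH4, THF/EtOH, 0 °C; solvent exchange without purification; then slow addition to Et3SiH (10 equiv), BF3·OEt2, CH2Cl2, −78 °C → −40 °C
Reagents that add atoms: none
Why: Ketone reduction followed by ionic hydrogenation of the carbinol, whose C4 cation is stabilised by the 5- and 7-benzyloxy groups and should form at −78 °C, where the C2–O1 bond stays intact; C2 and C3 are not touched, and C3 stops being epimerisable once the ketone is gone.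

Step 6
Reactants: 11 3-fluorocatechol (3-fluorobenzene-1,2-diol)
Product: 12 1,2-bis(benzyloxy)-3-fluorobenzene
Conditions: BnBr (2.2 equiv), K2CO3, DMF, rt → 50 °C
Reagents that add atoms: benzyl bromide, BrCc1ccccc1
Why: Williamson etherification of both phenols.

Step 7
Reactants: 12 1,2-bis(benzyloxy)-3-fluorobenzene; 13 2-(benzyloxy)-N-methoxy-N-methylacetamide
Product: 14 2-(benzyloxy)-1-[3,4-bis(benzyloxy)-2-fluorophenyl]ethan-1-one
Conditions: n-BuLi, THF, −78 °C; then 13, −78 °C; aq. NH4Cl
Reagents that add atoms: none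
Why: Fluorine-directed ortho-lithiation at the most acidic ring C–H (kept at −78 °C so that LiF is not lost to an aryne), then Weinreb ketone synthesis, whose chelated tetrahedral adduct prevents a second addition.

Step 8
Reactants: 14 2-(benzyloxy)-1-[3,4-bis(benzyloxy)-2-fluorophenyl]ethan-1-one
Product: 15 (Z)-{[2-(benzyloxy)-1-(3,4-bis(benzyloxy)-2-fluorophenyl)ethenyl]oxy}trimethylsilane
Conditions: TMSOTf, Et3N, CH2Cl2, 0 °C
Reagents that add atoms: trimethylsilyl trifluoromethanesulfonate, C[Si](C)(C)OS(=O)(=O)C(F)(F)F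
Why: Soft enolisation and O-silylation as in step 3.

Step 9
Reactants: 15 (Z)-{[2-(benzyloxy)-1-(3,4-bis(benzyloxy)-2-fluorophenyl)ethenyl]oxy}trimethylsilane; 6 3,4-bis(benzyloxy)benzaldehyde
Product: 17 (2R,3R)-3,7,8-tris(benzyloxy)-2-[3,4-bis(benzyloxy)phenyl]chroman-4-one, via silyl aldolate 16 (not isolated)
Conditions: N-tosyltryptophan-derived B-butyl-1,3,2-oxazaborolidin-5-one (20 mol %), EtCN, −78 °C; then CsF (0.3 equiv), DMF, −78 °C → rt
Reagents that add atoms: none
Why: The same Mukaiyama aldol/fluoride-triggered SNAr annulation as in step 4 with the same catalyst antipode, so C2 (R) is again catalyst-set and C3 (R) again relaxes to trans, the ketone ortho to C8a–F activating the displacement.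

Step 10
Reactants: 17 (2R,3R)-3,7,8-tris(benzyloxy)-2-[3,4-bis(benzyloxy)phenyl]chroman-4-one
Product: 18 (2R,3S,4R)-3,7,8-tris(benzyloxy)-2-[3,4-bis(benzyloxy)phenyl]chroman-4-ol
Conditions: NaBH4, THF/MeOH, 0 °C
Reagents that add atoms: none
Why: Axial hydride delivery to the chromanone should give mainly the equatorial 3,4-trans carbinol; the C4 configuration is of no consequence because it is lost on ionisation in step 11.

Step 11
Reactants: 18 (2R,3S,4R)-3,7,8-tris(benzyloxy)-2-[3,4-bis(benzyloxy)phenyl]chroman-4-ol; 10 penta-O-benzyl-(+)-catechin (3 equiv, excess recovered)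
Product: 19 deca-O-benzyl dimer: (2R,3S,4S)-3,7,8-tris(benzyloxy)-2-[3,4-bis(benzyloxy)phenyl]chroman-4-yl bonded to C8 of (2R,3S)-3,5,7-tris(benzyloxy)-2-[3,4-bis(benzyloxy)phenyl]chromane
Conditions: BF3·OEt2 (0.5 equiv), CH2Cl2, −40 °C → 0 °C
Reagents that add atoms: none
Why: Lewis-acid ionisation of the C4 carbinol to a benzylic cation stabilised by the para 7-benzyloxy group and the ring oxygen, with loss of water, then Friedel–Crafts alkylation at C8 of 10 (C6 is flanked by two benzyloxy groups); the arene should enter anti to the 3-benzyloxy group, giving the 3,4-trans (4S) linkage.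

Step 12
Reactants: 19 deca-O-benzyl dimer
Product: 20 target CNP0231186.1, (2R,3S,4S)-3,7,8,3',4'-pentahydroxyflavan-(4→8)-(2R,3S)-3,5,7,3',4'-pentahydroxyflavan
Conditions: H2 (1 atm), Pd(OH)2/C, THF/MeOH/H2O, rt
Reagents that add atoms: none
Why: Hydrogenolysis of all ten benzyl ethers (eight aryl, two alkyl) under neutral conditions that leave the interflavan C–C bond, the two C2–O1 bonds and every stereocentre untouched.

Compound list
1 | 1,3,5-trifluorobenzene | Fc1cc(F)cc(F)c1 | starting material
2 | 1,3-bis(benzyloxy)-5-fluorobenzene | Fc1cc(OCc2ccccc2)cc(OCc2ccccc2)c1 | intermediate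
3 | 2-(benzyloxy)acetic acid | OC(=O)COCc1ccccc1 | starting material
4 | 2-(benzyloxy)-1-[2,4-bis(benzyloxy)-6-fluorophenyl]ethan-1-one | O=C(COCc1ccccc1)c1c(F)cc(OCc2ccccc2)cc1OCc1ccccc1 | intermediate
5 | (Z)-{[2-(benzyloxy)-1-(2,4-bis(benzyloxy)-6-fluorophenyl)ethenyl]oxy}trimethylsilane | C[Si](C)(C)O/C(=C\OCc1ccccc1)c1c(F)cc(OCc2ccccc2)cc1OCc1ccccc1 | intermediate
6 | 3,4-bis(benzyloxy)benzaldehyde | O=Cc1ccc(OCc2ccccc2)c(OCc2ccccc2)c1 | starting material
7 | (2R,3R)-2-(benzyloxy)-1-[2,4-bis(benzyloxy)-6-fluorophenyl]-3-[3,4-bis(benzyloxy)phenyl]-3-(trimethylsilyloxy)propan-1-one (silyl aldolate, not isolated) | C[Si](C)(C)O[C@H](c1ccc(OCc2ccccc2)c(OCc2ccccc2)c1)[C@@H](OCc1ccccc1)C(=O)c1c(F)cc(OCc2ccccc2)cc1OCc1ccccc1 | intermediate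
8 | (2R,3R)-3,5,7-tris(benzyloxy)-2-[3,4-bis(benzyloxy)phenyl]chroman-4-one | O=C1c2c(OCc3ccccc3)cc(OCc3ccccc3)cc2O[C@H](c2ccc(OCc3ccccc3)c(OCc3ccccc3)c2)[C@H]1OCc1ccccc1 | intermediate
9 | (2R,3S,4R)-3,5,7-tris(benzyloxy)-2-[3,4-bis(benzyloxy)phenyl]chroman-4-ol (4-carbinol, not isolated) | O[C@@H]1c2c(OCc3ccccc3)cc(OCc3ccccc3)cc2O[C@H](c2ccc(OCc3ccccc3)c(OCc3ccccc3)c2)[C@H]1OCc1ccccc1 | intermediate
10 | (2R,3S)-3,5,7-tris(benzyloxy)-2-[3,4-bis(benzyloxy)phenyl]chromane (penta-O-benzyl-(+)-catechin) | C1c2c(OCc3ccccc3)cc(OCc3ccccc3)cc2O[C@H](c2ccc(OCc3ccccc3)c(OCc3ccccc3)c2)[C@H]1OCc1ccccc1 | intermediate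
11 | 3-fluorocatechol | Oc1cccc(F)c1O | starting material
12 | 1,2-bis(benzyloxy)-3-fluorobenzene | Fc1cccc(OCc2ccccc2)c1OCc1ccccc1 | intermediate
13 | 2-(benzyloxy)-N-methoxy-N-methylacetamide | CON(C)C(=O)COCc1ccccc1 | starting material
14 | 2-(benzyloxy)-1-[3,4-bis(benzyloxy)-2-fluorophenyl]ethan-1-one | O=C(COCc1ccccc1)c1ccc(OCc2ccccc2)c(OCc2ccccc2)c1F | intermediate
15 | (Z)-{[2-(benzyloxy)-1-(3,4-bis(benzyloxy)-2-fluorophenyl)ethenyl]oxy}trimethylsilane | C[Si](C)(C)O/C(=C\OCc1ccccc1)c1ccc(OCc2ccccc2)c(OCc2ccccc2)c1F | intermediate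
16 | (2R,3R)-2-(benzyloxy)-1-[3,4-bis(benzyloxy)-2-fluorophenyl]-3-[3,4-bis(benzyloxy)phenyl]-3-(trimethylsilyloxy)propan-1-one (silyl aldolate, not isolated) | C[Si](C)(C)O[C@H](c1ccc(OCc2ccccc2)c(OCc2ccccc2)c1)[C@@H](OCc1ccccc1)C(=O)c1ccc(OCc2ccccc2)c(OCc2ccccc2)c1F | intermediate
17 | (2R,3R)-3,7,8-tris(benzyloxy)-2-[3,4-bis(benzyloxy)phenyl]chroman-4-one | O=C1c2ccc(OCc3ccccc3)c(OCc3ccccc3)c2O[C@H](c2ccc(OCc3ccccc3)c(OCc3ccccc3)c2)[C@H]1OCc1ccccc1 | intermediate
18 | (2R,3S,4R)-3,7,8-tris(benzyloxy)-2-[3,4-bis(benzyloxy)phenyl]chroman-4-ol | O[C@@H]1c2ccc(OCc3ccccc3)c(OCc3ccccc3)c2O[C@H](c2ccc(OCc3ccccc3)c(OCc3ccccc3)c2)[C@H]1OCc1ccccc1 | intermediate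
19 | deca-O-benzyl dimer, upper unit (2R,3S,4S) joined from C4 to C8 of the (2R,3S) lower unit | O(Cc5ccccc5)c1ccc([C@H]2Oc3c(ccc(OCc5ccccc5)c3OCc5ccccc5)[C@@H](c3c(OCc5ccccc5)cc(OCc5ccccc5)c4c3O[C@H](c3ccc(OCc5ccccc5)c(OCc5ccccc5)c3)[C@@H](OCc5ccccc5)C4)[C@@H]2OCc5ccccc5)cc1OCc5ccccc5 | intermediate
20 | CNP0231186.1, (2R,3S,4S)-3,7,8,3',4'-pentahydroxyflavan-(4→8)-(2R,3S)-3,5,7,3',4'-pentahydroxyflavan | Oc1ccc([C@H]2Oc3c(ccc(O)c3O)[C@@H](c3c(O)cc(O)c4c3O[C@H](c3ccc(O)c(O)c3)[C@@H](O)C4)[C@@H]2O)cc1O | target

Total step count: 12. Longest linear sequence: 7 steps (steps 1–5, 11, 12; the upper branch, steps 6–10, 11, 12, is equally long).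

Steps most likely to fail

1. Step 4 (key step). What may go wrong: insufficient facial selectivity in the boron-catalysed aldol with the chelating α-benzyloxy enol silane; retro-aldol cleavage or β-elimination of the aldolate during the fluoride stage; erosion of enantiopurity by base-induced opening and reclosure of ring C. Fallback, still one flask but with a reagent-controlled closed transition state instead of a catalyst-controlled open one: it sets out from ketone 4, bypassing 5. Ketone 4 is enolised with diisopinocampheylboron triflate and iPr2NEt (antipode chosen for Si-face attack) and treated with 6 at −78 °C. Peroxide cleavage of the boron aldolate gives the syn β-hydroxy ketone (2S,3R)-2-(benzyloxy)-1-[2,4-bis(benzyloxy)-6-fluorophenyl]-3-[3,4-bis(benzyloxy)phenyl]-3-hydroxypropan-1-one F1. K2CO3 and DMF are then added to the same flask, so that SNAr closure occurs with epimerisation of C3 to trans. The fallback returns to the route at 8. If needed, F1 can be taken out and enriched by crystallisation before closure.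

2. Step 11. What may go wrong: sluggish or unselective ionisation of the 5-deoxy carbinol, with elimination or self-condensation competing; incomplete C8-over-C6 or 3,4-trans-over-cis selectivity.

3. Step 2. What may go wrong: acylation at the site between the two benzyloxy groups, decarbonylation of the alkoxyacetyl electrophile, or acid-induced loss of a benzyl group. Fallback with the regiochemistry fixed by a halogen: it sets out from 2. NBS in MeCN at 0 °C should brominate ortho to fluorine and para to a benzyloxy group, giving 1,5-bis(benzyloxy)-2-bromo-3-fluorobenzene F2. Bromine–lithium exchange with n-BuLi in THF at −78 °C and acylation with Weinreb amide 13 then return to the route at 4.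

Further compounds
F1 | step 4 | (2S,3R)-2-(benzyloxy)-1-[2,4-bis(benzyloxy)-6-fluorophenyl]-3-[3,4-bis(benzyloxy)phenyl]-3-hydroxypropan-1-one | O[C@H](c1ccc(OCc2ccccc2)c(OCc2ccccc2)c1)[C@H](OCc1ccccc1)C(=O)c1c(F)cc(OCc2ccccc2)cc1OCc1ccccc1
F2 | step 2 | 1,5-bis(benzyloxy)-2-bromo-3-fluorobenzene | Brc1c(F)cc(OCc2ccccc2)cc1OCc1ccccc1
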